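## Retrosynthetic overview

1. Rings: A = methylcyclohexene, B = seven-membered enol lactone, C = benzene, D = quinone, E = thiazine 1,1-dioxide. Ring E is made last by hypotaurine annulation of quinone D, which is unmasked from a 5,8-dimethoxynaphthalene.
2. Rings B and A are closed together by one ruthenium-catalysed ring-closing dienyne metathesis (vinyl ester, then methyl alkyne, then trisubstituted alkene). Its last event closes ring A by forming the C(CH3)=CH double bond.
3. Enabling feature: the 1-acyloxy-1,3-diene O–CH=C–C(CH3)=CH that straddles the A/B ring fusion. The enol-ester CH of ring B and the CH of ring A map onto alkene carbons; the ring-fusion sp2 carbon and the methyl-bearing carbon map onto the two carbons of a propynyl group on the quaternary centre.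
4. The quaternary stereocentre comes from a copper–NHC-catalysed enantioselective SN2′ alkynylation of an (E)-3-arylbut-2-enyl phosphate. The vinyl group so formed is extended to the 4-methylpent-3-enyl chain by hydroboration and Suzuki–Miyaura coupling.
5. Ring C is built by o-quinodimethane Diels–Alder benzannulation of an enynoate onto the dimethoxybenzene (ring D precursor). Ring order: D (given), C, then B and A in one flask, quinone, E.

Key step: step 12

Remark (assumption on the chemistry): the quaternary carbon of the target is S (CIP order: ring-fusion sp2 carbon > aryl > CH2 > CH3); compounds 18 to 26 have the same spatial arrangement but are named R because the propynyl group ranks below the aryl group, and the ligand enantiomer in step 8 is chosen accordingly.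

## Route

Step 1
Reactants: 1 (2E)-3-methylpent-2-en-4-yn-1-ol; 2 tert-butyldimethylsilyl chloride
Product: 3 tert-butyldimethyl{[(2E)-3-methylpent-2-en-4-yn-1-yl]oxy}silane
Conditions: imidazole, DMF, 0 °C to rt
Reagents that add atoms: tert-butyldimethylsilyl chloride (TBSCl), CC(C)(C)[Si](C)(C)Cl
Why: Imidazole-mediated silylation of the primary allylic alcohol is routine and leaves the alkyne C–H and the E-alkene untouched.

Step 2
Reactants: 3; 4 di-tert-butyl dicarbonate
Product: 6 tert-butyl (4E)-6-[(tert-butyldimethylsilyl)oxy]-4-methylhex-4-en-2-ynoate, via lithium acetylide 5 (not isolated)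
Conditions: n-BuLi, THF, −78 °C; then Boc2O, −78 °C to 0 °C
Reagents that add atoms: di-tert-butyl dicarbonate (Boc2O), CC(C)(C)OC(=O)OC(=O)OC(C)(C)C
Why: Deprotonation of the terminal alkyne and C-acylation of the acetylide with the dicarbonate is a standard alkynoate synthesis.

Step 3
Reactants: 7 1,4-dimethoxy-2,3-dimethylbenzene; 8 N-bromosuccinimide
Product: 10 2,3-bis(bromomethyl)-1,4-dimethoxybenzene, via monobromide 9 (not isolated)
Conditions: NBS (2.1 equiv), AIBN (cat.), PhCF3, 85 °C, visible light
Reagents that add atoms: N-bromosuccinimide (NBS), O=C1CCC(=O)N1Br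
Why: Wohl–Ziegler benzylic bromination under radical-chain conditions in a non-polar solvent should favour the two benzylic methyl groups over the electron-rich ring.

Step 4
Reactants: 10; 6
Product: 12 tert-butyl 3-[(2E)-4-[(tert-butyldimethylsilyl)oxy]but-2-en-2-yl]-5,8-dimethoxy-1,4-dihydronaphthalene-2-carboxylate, via o-quinodimethane 11 (not isolated)
Conditions: NaI (4 equiv), DMF, 70 °C, slow addition of 10 (1.5 equiv) to 6
Reagents that add atoms: 2,3-bis(bromomethyl)-1,4-dimethoxybenzene (10), COc1ccc(OC)c(CBr)c1CBr
Why: Iodide-induced 1,4-elimination gives the o-quinodimethane, which the electron-poor alkynoate should trap in a Diels–Alder reaction driven by re-aromatisation; the diene is symmetrical, so no regiochemistry arises.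

Step 5
Reactants: 12
Product: 13 tert-butyl 3-[(2E)-4-[(tert-butyldimethylsilyl)oxy]but-2-en-2-yl]-5,8-dimethoxynaphthalene-2-carboxylate
Conditions: DDQ (1.1 equiv), toluene, rt
Reagents that add atoms: none
Why: DDQ dehydrogenation (aromatisation) of a 1,4-dihydronaphthalene is fast at room temperature and should spare the silyl ether and the E-alkene.

Step 6
Reactants: 13
Product: 14 tert-butyl 3-[(2E)-4-hydroxybut-2-en-2-yl]-5,8-dimethoxynaphthalene-2-carboxylate
Conditions: TBAF, AcOH (1 equiv), THF, 0 °C
Reagents that add atoms: none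
Why: Buffered fluoride desilylation frees the allylic alcohol without ionising it; the E geometry keeps the hydroxyl away from the ester.

Step 7
Reactants: 14; 15 diethyl chlorophosphate
Product: 16 tert-butyl 3-[(2E)-4-[(diethoxyphosphoryl)oxy]but-2-en-2-yl]-5,8-dimethoxynaphthalene-2-carboxylate
Conditions: Et3N, DMAP (cat.), CH2Cl2, 0 °C
Reagents that add atoms: diethyl chlorophosphate, CCOP(=O)(Cl)OCC
Why: DMAP-catalysed phosphorylation of the primary allylic alcohol installs the leaving group for the allylic substitution.

Step 8
Reactants: 16; 17 di(isobutyl)(prop-1-yn-1-yl)aluminium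
Product: 18 tert-butyl 5,8-dimethoxy-3-[(3R)-3-methylhex-1-en-4-yn-3-yl]naphthalene-2-carboxylate
Conditions: CuCl2·2H2O (5 mol %), chiral sulfonate-bearing imidazolinium salt (NHC precursor, 5.5 mol %), THF, −15 °C; 17 pre-formed from propyne, i-Bu2AlH, Et3N (5 mol %), hexane, 22 °C
Reagents that add atoms: di(isobutyl)(prop-1-yn-1-yl)aluminium, CC#C[Al](CC(C)C)CC(C)C
Why: Copper–NHC-catalysed enantioselective allylic substitution (SN2′) of an aryl-substituted trisubstituted allylic phosphate with an alkynylaluminium reagent should deliver the propynyl group to the aryl- and methyl-bearing alkene carbon, the chiral carbene ligand selecting the face of the E-alkene and so setting the quaternary stereocentre (ligand enantiomer chosen for R).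

Step 9
Reactants: 18; 19 1-bromo-2-methylprop-1-ene
Product: 21 tert-butyl 3-[(4R)-4,8-dimethylnon-7-en-2-yn-4-yl]-5,8-dimethoxynaphthalene-2-carboxylate, via alkylborane 20 (not isolated)
Conditions: 9-BBN, THF, rt; then 19, PdCl2(dppf) (5 mol %), K3PO4 (aq.), DMF, 50 °C
Reagents that add atoms: 1-bromo-2-methylprop-1-ene, CC(C)=CBr
Why: Anti-Markovnikov hydroboration of the only monosubstituted alkene with 9-BBN (the hindered internal alkyne reacts far more slowly) followed by B-alkyl Suzuki–Miyaura coupling should extend the vinyl group without touching the stereocentre.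

Step 10
Reactants: 21
Product: 23 3-[(4R)-4,8-dimethylnon-7-en-2-yn-4-yl]-5,8-dimethoxynaphthalene-2-carboxylic acid, via trimethylsilyl ester 22 (not isolated)
Conditions: TMSOTf, 2,6-lutidine, CH2Cl2, 0 °C; aqueous work-up at pH 4
Reagents that add atoms: none
Why: Silyl-triflate-mediated tert-butyl ester cleavage (alkyl–oxygen fission, the cation leaving as 2-methylpropene) is insensitive to the steric shielding of the carboxyl group and avoids protic acid at the trisubstituted alkene.

Step 11
Reactants: 23; 24 lithium ethenolate
Product: 26 ethenyl 3-[(4R)-4,8-dimethylnon-7-en-2-yn-4-yl]-5,8-dimethoxynaphthalene-2-carboxylate, via acid chloride 25 (not isolated)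
Conditions: 1-chloro-N,N,2-trimethylprop-1-en-1-amine, CH2Cl2, 0 °C to rt; then added to 24 (from THF and n-BuLi, rt, 16 h), THF, −78 °C to 0 °C
Reagents that add atoms: lithium ethenolate, [Li+].[O-]C=C
Why: Neutral acid chloride formation and O-acylation of the lithium enolate of acetaldehyde (from cycloreversion of lithiated THF) should give the vinyl ester without a π-acidic metal, which would add the acid to the neighbouring alkyne.

Step 12
Reactants: 26
Product: 27 (S)-dimethoxy tetracycle: 5,8-dimethoxynaphthalene fused to ring B (enol lactone Ar–CO–O–CH=C) and ring A (2-methylcyclohex-2-ene whose quaternary carbon carries CH3 and the arene)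
Conditions: second-generation Hoveyda–Grubbs catalyst RuCl2(H2IMes)(=CH-C6H4-2-OiPr) (10 mol % in two portions), toluene (0.002 M), 80 °C, argon sparge
Reagents that add atoms: none
Why: Proposed new method: ene-first ring-closing dienyne metathesis, in which the ruthenium alkylidene loads onto the vinyl ester to give an acyloxycarbene, this inserts the tethered methyl alkyne in the exo sense (the O–CH carbon bonds to the alkyne carbon on the quaternary centre), and the resulting ruthenium vinylcarbene on the methyl-bearing carbon closes onto the trisubstituted alkene, releasing 2-methylpropene through a Ru=C(CH3)2 carrier. The closest known reaction types are the ruthenium-catalysed dienyne ring-closing cascade to fused bicyclic 1,3-dienes and the intermolecular enyne metathesis of alkynes with enol ethers; a vinyl carboxylate as the initiating alkene of a ring-closing cascade has not been shown and an acyloxycarbene can lose carboxylic acid, hence the label. Ring B closes by 7-exo-dig enyne ring closure (new C=C between the enol-ester CH and the ring-fusion carbon) and ring A by six-membered ring-closing olefin metathesis that forms the C(CH3)=CH bond. No stereocentre is created: the quaternary centre is untouched and both new double bonds lie in rings A and B, which fixes their geometry. The selectivity needed is the site of initiation, because initiation at the side-chain alkene would lead to 5-exo closure onto the alkyne and a cyclopentene; the 2-methylprop-1-enyl terminus makes that alkene inert to initiation yet competent as the intramolecular terminator, and the tether excludes the endo mode (an eight-membered ring).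

Step 13
Reactants: 27; 28 water
Product: 29 (S)-naphthoquinone of rings A to D (27 with the dimethoxybenzene ring turned into the 1,4-quinone)
Conditions: (NH4)2Ce(NO3)6 (2.5 equiv), MeCN/H2O 4:1, 0 °C, 15 min
Reagents that add atoms: water, O
Why: Oxidative demethylation of the 1,4-dimethoxyarene with ceric ammonium nitrate (two one-electron oxidations, water delivering the quinone oxygens) should be much faster at 0 °C than oxidation of the acyloxydiene.

Step 14
Reactants: 29; 30 hypotaurine (2-aminoethanesulfinic acid)
Product: 34 CNP0348176.1 (target), via sulfonylhydroquinone 31 (not isolated), via sulfonylquinone 32 (not isolated), via aminohydroquinone 33 (not isolated)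
Conditions: hypotaurine (1.5 equiv), MeCN/EtOH/H2O, air, rt; chromatographic separation from the regioisomer
Reagents that add atoms: hypotaurine, NCCS(=O)O
Why: Conjugate addition of the sulfinate to the quinone carbon β to the more electrophilic carbonyl (the one on the ring carbon para to the lactone carbonyl), air oxidation, intramolecular conjugate addition of the amine to the neighbouring carbon and a second air oxidation should give the thiazine dioxide with sulfur next to the carbonyl para to the alkyl-bearing carbon; the regioisomer is expected as a by-product.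

## Compound list

1 | (2E)-3-methylpent-2-en-4-yn-1-ol | C#C/C(C)=C/CO | starting material
2 | tert-butyldimethylsilyl chloride | CC(C)(C)[Si](C)(C)Cl | starting material
3 | tert-butyldimethyl{[(2E)-3-methylpent-2-en-4-yn-1-yl]oxy}silane | C#C/C(C)=C/CO[Si](C)(C)C(C)(C)C | intermediate
4 | di-tert-butyl dicarbonate | CC(C)(C)OC(=O)OC(=O)OC(C)(C)C | starting material
5 | lithium acetylide of 3 | [Li]C#C/C(C)=C/CO[Si](C)(C)C(C)(C)C | intermediate
6 | tert-butyl (4E)-6-[(tert-butyldimethylsilyl)oxy]-4-methylhex-4-en-2-ynoate | CC(C)(C)OC(=O)C#C/C(C)=C/CO[Si](C)(C)C(C)(C)C | intermediate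
7 | 1,4-dimethoxy-2,3-dimethylbenzene | COc1ccc(OC)c(C)c1C | starting material
8 | N-bromosuccinimide | O=C1CCC(=O)N1Br | starting material
9 | 2-(bromomethyl)-1,4-dimethoxy-3-methylbenzene (monobromide) | COc1ccc(OC)c(CBr)c1C | intermediate
10 | 2,3-bis(bromomethyl)-1,4-dimethoxybenzene | COc1ccc(OC)c(CBr)c1CBr | intermediate
11 | 1,4-dimethoxy-5,6-dimethylidenecyclohexa-1,3-diene (o-quinodimethane) | COC1=CC=C(OC)C(=C)C1=C | intermediate
12 | tert-butyl 3-[(2E)-4-[(tert-butyldimethylsilyl)oxy]but-2-en-2-yl]-5,8-dimethoxy-1,4-dihydronaphthalene-2-carboxylate | COc1ccc(OC)c2c1CC(C(=O)OC(C)(C)C)=C(C2)/C(C)=C/CO[Si](C)(C)C(C)(C)C | intermediate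
13 | tert-butyl 3-[(2E)-4-[(tert-butyldimethylsilyl)oxy]but-2-en-2-yl]-5,8-dimethoxynaphthalene-2-carboxylate | COc1ccc(OC)c2cc(C(=O)OC(C)(C)C)c(cc12)/C(C)=C/CO[Si](C)(C)C(C)(C)C | intermediate
14 | tert-butyl 3-[(2E)-4-hydroxybut-2-en-2-yl]-5,8-dimethoxynaphthalene-2-carboxylate | COc1ccc(OC)c2cc(C(=O)OC(C)(C)C)c(cc12)/C(C)=C/CO | intermediate
15 | diethyl chlorophosphate | CCOP(=O)(Cl)OCC | starting material
16 | tert-butyl 3-[(2E)-4-[(diethoxyphosphoryl)oxy]but-2-en-2-yl]-5,8-dimethoxynaphthalene-2-carboxylate | COc1ccc(OC)c2cc(C(=O)OC(C)(C)C)c(cc12)/C(C)=C/COP(=O)(OCC)OCC | intermediate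
17 | di(isobutyl)(prop-1-yn-1-yl)aluminium | CC#C[Al](CC(C)C)CC(C)C | starting material (reagent, made in the flask from propyne and i-Bu2AlH)
18 | tert-butyl 5,8-dimethoxy-3-[(3R)-3-methylhex-1-en-4-yn-3-yl]naphthalene-2-carboxylate | C=C[C@](c1cc2c(OC)ccc(OC)c2cc1C(=O)OC(C)(C)C)(C)C#CC | intermediate
19 | 1-bromo-2-methylprop-1-ene | CC(C)=CBr | starting material
20 | tert-butyl 3-[(3R)-1-(9-borabicyclo[3.3.1]nonan-9-yl)-3-methylhex-4-yn-3-yl]-5,8-dimethoxynaphthalene-2-carboxylate (alkylborane) | B1(C2CCCC1CCC2)CC[C@](c1cc2c(OC)ccc(OC)c2cc1C(=O)OC(C)(C)C)(C)C#CC | intermediate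
21 | tert-butyl 3-[(4R)-4,8-dimethylnon-7-en-2-yn-4-yl]-5,8-dimethoxynaphthalene-2-carboxylate | CC(C)=CCC[C@](c1cc2c(OC)ccc(OC)c2cc1C(=O)OC(C)(C)C)(C)C#CC | intermediate
22 | trimethylsilyl 3-[(4R)-4,8-dimethylnon-7-en-2-yn-4-yl]-5,8-dimethoxynaphthalene-2-carboxylate | CC(C)=CCC[C@](c1cc2c(OC)ccc(OC)c2cc1C(=O)O[Si](C)(C)C)(C)C#CC | intermediate
23 | 3-[(4R)-4,8-dimethylnon-7-en-2-yn-4-yl]-5,8-dimethoxynaphthalene-2-carboxylic acid | CC(C)=CCC[C@](c1cc2c(OC)ccc(OC)c2cc1C(=O)O)(C)C#CC | intermediate
24 | lithium ethenolate | [Li+].[O-]C=C | starting material (reagent, made in the flask from THF and n-BuLi)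
25 | 3-[(4R)-4,8-dimethylnon-7-en-2-yn-4-yl]-5,8-dimethoxynaphthalene-2-carbonyl chloride | CC(C)=CCC[C@](c1cc2c(OC)ccc(OC)c2cc1C(=O)Cl)(C)C#CC | intermediate
26 | ethenyl 3-[(4R)-4,8-dimethylnon-7-en-2-yn-4-yl]-5,8-dimethoxynaphthalene-2-carboxylate | CC(C)=CCC[C@](c1cc2c(OC)ccc(OC)c2cc1C(=O)OC=C)(C)C#CC | intermediate
27 | (S)-dimethoxy tetracycle (rings A and B closed; 5,8-dimethoxynaphthalene) | CC1=CCC[C@]2(C)C1=COC(=O)c1cc3c(OC)ccc(OC)c3cc12 | intermediate
28 | water | O | starting material
29 | (S)-naphthoquinone of rings A to D | CC1=CCC[C@]2(C)C1=COC(=O)c1cc3c(cc12)C(=O)C=CC3=O | intermediate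
30 | hypotaurine (2-aminoethanesulfinic acid) | NCCS(=O)O | starting material
31 | (S)-3-(2-aminoethylsulfonyl)naphthohydroquinone (sulfonylhydroquinone) | CC1=CCC[C@]2(C)C1=COC(=O)c1cc3c(O)c(S(=O)(=O)CCN)cc(O)c3cc12 | intermediate
32 | (S)-3-(2-aminoethylsulfonyl)naphthoquinone (sulfonylquinone) | CC1=CCC[C@]2(C)C1=COC(=O)c1cc3c(cc12)C(=O)C=C(C3=O)S(=O)(=O)CCN | intermediate
33 | (S)-thiazine-fused naphthohydroquinone (aminohydroquinone) | CC1=CCC[C@]2(C)C1=COC(=O)c1cc3c(O)c4c(c(O)c3cc12)NCCS4(=O)=O | intermediate
34 | CNP0348176.1 | CC1=CCC[C@]2(C)C1=COC(=O)c1cc3c(cc12)C(=O)C1=C(C3=O)S(=O)(=O)CCN1 | target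

## Step count and risks

Total step count: 14. Longest linear sequence: 13 steps (steps 1, 2 and 4 to 14); step 3 is a one-step side branch.

Steps most likely to fail:

1. Step 12 (Proposed new method). What may go wrong: the catalyst may be arrested at the acyloxycarbene stage (loss of carboxylic acid from the ruthenium carbene), or metathesis may start at the side-chain alkene and close 5-exo onto the alkyne. Fallback with known chemistry, setting out from acid 23 and coming back at 27: acid 23 is cyclised with Ph3PAuCl/AgOTf (CH2Cl2, rt, 6-exo-dig addition of the carboxyl group to the alkyne) to the (Z)-ethylidene lactone F1, which LiOH (aq. THF, then acidification) opens to the ethyl ketone acid F2. OsO4 (cat.)/NaIO4/2,6-lutidine cleaves the trisubstituted alkene to the keto aldehyde F3. KOH in MeOH then effects the intramolecular aldol condensation (ketone α-CH2 onto the aldehyde, then dehydration) to the cyclohexenone acid F4, so ring A is still closed through the C(CH3)=CH bond. Dimethylsulfonium methylide (Me3S+ I−, KHMDS, THF) adds to the ketone to give the spiro-epoxide F5. Warming its caesium carboxylate (Cs2CO3, DMF, 60 °C) opens the epoxide at CH2 to the hydroxy lactone F6, which closes ring B. Syn-dehydration with methyl N-(triethylammoniosulfonyl)carbamate (Burgess reagent), for which the only β-hydrogens sit on the O–CH2 carbon, gives 27.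

2. Step 14. What may go wrong: poor site selectivity between the two quinone CH carbons, amine-first addition leading to the regioisomer, and aminolysis of the enol lactone by free hypotaurine. Fallback, setting out from quinone 29 and coming back at 34: 29 is treated with sodium 2-[(tert-butoxycarbonyl)amino]ethanesulfinate in aqueous MeCN/AcOH, so that only sulfur can add; this gives the carbamate-protected sulfonyl hydroquinone F7, which Ag2O oxidises to the sulfonylquinone F8. TFA (CH2Cl2, 0 °C) removes the carbamate to give the ammonium trifluoroacetate F9. Neutralisation (NaHCO3, aq. MeCN, air) lets the amine add to the neighbouring quinone carbon and air oxidation gives 34. This removes the amine-first channel and keeps free amine away from the lactone; the intrinsic site preference of the sulfinate is unchanged, so a minor regioisomer may still need to be separated at F7.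

3. Step 8. What may go wrong: insufficient facial discrimination by the copper–NHC complex, because the ortho ester sits next to the reacting alkene. Fallback, setting out from phosphate 16 and coming back at 18: catalyst control is given up; the substitution is run with an achiral copper–NHC catalyst (CuCl2·2H2O, 1,3-dimesitylimidazolinium chloride) to give the racemic enyne F10, and the R enantiomer 18 is isolated by preparative chromatography on a chiral stationary phase.

Further compounds
F1 | step 12 | (S)-(Z)-ethylidene lactone: six-membered enol lactone from addition of the carboxyl group of 23 to the alkyne | C/C=C1\OC(=O)c2cc3c(OC)ccc(OC)c3cc2[C@]1(C)CCC=C(C)C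
F2 | step 12 | 3-[(4S)-4,8-dimethyl-3-oxonon-7-en-4-yl]-5,8-dimethoxynaphthalene-2-carboxylic acid | CCC(=O)[C@@](C)(CCC=C(C)C)c1cc2c(OC)ccc(OC)c2cc1C(=O)O
F3 | step 12 | 5,8-dimethoxy-3-[(4S)-4-methyl-1,5-dioxoheptan-4-yl]naphthalene-2-carboxylic acid | CCC(=O)[C@@](C)(CCC=O)c1cc2c(OC)ccc(OC)c2cc1C(=O)O
F4 | step 12 | 3-[(1S)-1,3-dimethyl-2-oxocyclohex-3-en-1-yl]-5,8-dimethoxynaphthalene-2-carboxylic acid | CC1=CCC[C@](C)(C1=O)c1cc2c(OC)ccc(OC)c2cc1C(=O)O
F5 | step 12 | 3-[(4S)-4,8-dimethyl-1-oxaspiro[2.5]oct-7-en-4-yl]-5,8-dimethoxynaphthalene-2-carboxylic acid (either configuration at the spiro carbon) | CC1=CCC[C@](C)(C12CO2)c1cc2c(OC)ccc(OC)c2cc1C(=O)O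
F6 | step 12 | (S)-hydroxy lactone: 27 hydrated across the enol-ester double bond (OH on the ring-fusion carbon, O–CH2 in ring B) | CC1=CCC[C@]2(C)C1(O)COC(=O)c1cc3c(OC)ccc(OC)c3cc12
F7 | step 14 | (S)-3-{2-[(tert-butoxycarbonyl)amino]ethylsulfonyl}naphthohydroquinone of rings A to D | CC1=CCC[C@]2(C)C1=COC(=O)c1cc3c(O)c(S(=O)(=O)CCNC(=O)OC(C)(C)C)cc(O)c3cc12
F8 | step 14 | (S)-3-{2-[(tert-butoxycarbonyl)amino]ethylsulfonyl}naphthoquinone of rings A to D | CC1=CCC[C@]2(C)C1=COC(=O)c1cc3c(cc12)C(=O)C=C(C3=O)S(=O)(=O)CCNC(=O)OC(C)(C)C
F9 | step 14 | (S)-3-(2-ammonioethylsulfonyl)naphthoquinone trifluoroacetate | CC1=CCC[C@]2(C)C1=COC(=O)c1cc3c(cc12)C(=O)C=C(C3=O)S(=O)(=O)CC[NH3+].[O-]C(=O)C(F)(F)F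
F10 | step 8 | racemic tert-butyl 5,8-dimethoxy-3-(3-methylhex-1-en-4-yn-3-yl)naphthalene-2-carboxylate | C=CC(C)(C#CC)c1cc2c(OC)ccc(OC)c2cc1C(=O)OC(C)(C)C
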